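## Retrosynthetic overview

1. Target 44 ⇐ (2E,4E)-dienal 41 (aldehyde reduction, acetylation, desilylation) ⇐ Mukaiyama aldol condensation of the C3 acetaldehyde arm of 33 with enal 38.
2. 33 ⇐ exo-face vinyl cuprate 1,4-addition to bicyclic enoate 26 (sets C3, then C2 by equilibration).
3. 26 ⇐ β-hydroxy ester 21 (selenoxide elimination) ⇐ SmI2 intramolecular Reformatsky closure of keto bromo ester 18 (C1–C2 bond; the tether fixes the C1 carbinol).
4. 18 ⇐ ketol 4 by 1,2-carbonyl transposition and extension of the allyl group to the bromo ester chain.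
5. 4 ⇐ ketoreductase desymmetrisation of prochiral dione 3. Ring order: the six-membered ring comes from the commercial dione; the seven-membered ring is closed onto it in step 13.

Assumption: the SMILES is read as methyl (1S,2S,3R,6R,7S)-3-[(2E,4E)-1-acetoxy-6-hydroxy-6-methylhepta-2,4-dien-2-yl]-1,7-dihydroxy-6-methylbicyclo[4.3.1]decane-2-carboxylate; locants below follow this numbering (side-chain carbons C1'–C7'), TBS = tert-butyldimethylsilyl, TES = triethylsilyl.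

## Route

Step 1
Reactants: 1 2-methylcyclohexane-1,3-dione; 2 allyl bromide
Product: 3 2-methyl-2-(prop-2-en-1-yl)cyclohexane-1,3-dione
Conditions: 1 M aq. NaOH, rt
Reagents that add atoms: none
Why: C-allylation of the stabilised 1,3-dione enolate in water gives the prochiral 2,2-disubstituted dione.

Step 2
Reactants: 3 2-methyl-2-(prop-2-en-1-yl)cyclohexane-1,3-dione
Product: 4 (2S,3S)-3-hydroxy-2-methyl-2-(prop-2-en-1-yl)cyclohexan-1-one
Conditions: ketoreductase (S-selective, NADPH-dependent), NADP+ (cat.), i-PrOH, phosphate buffer pH 7, 30 °C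
Reagents that add atoms: none
Why: Enzymatic desymmetrising reduction of one enantiotopic carbonyl sets the carbinol (S) and with it the quaternary carbon, hydroxyl cis to allyl, as known for yeast-type reductases on this substrate.

Step 3
Reactants: 4 (2S,3S)-3-hydroxy-2-methyl-2-(prop-2-en-1-yl)cyclohexan-1-one
Product: 5 (2S,3S)-3-(TBSO)-2-methyl-2-(prop-2-en-1-yl)cyclohexan-1-one
Conditions: TBSOTf, 2,6-lutidine, CH2Cl2, 0 °C
Reagents that add atoms: tert-butyldimethylsilyl trifluoromethanesulfonate, CC(C)(C)[Si](C)(C)OS(=O)(=O)C(F)(F)F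
Why: Silyl triflate protects the hindered neopentyl-type secondary alcohol without touching the ketone.

Step 4
Reactants: 5 (2S,3S)-3-(TBSO)-2-methyl-2-(prop-2-en-1-yl)cyclohexan-1-one
Product: 7 (5S,6S)-5-(TBSO)-6-methyl-6-(prop-2-en-1-yl)cyclohex-1-en-1-yl trifluoromethanesulfonate, via potassium enolate 6 (not isolated)
Conditions: KN(SiMe3)2, THF, −78 °C; then PhNTf2, −78 → 0 °C
Reagents that add atoms: N-phenylbis(trifluoromethanesulfonimide), FC(F)(F)S(=O)(=O)N(c1ccccc1)S(=O)(=O)C(F)(F)F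
Why: Enol triflate formation is regiospecific because the other α-carbon is quaternary.

Step 5
Reactants: 7 (5S,6S)-5-(TBSO)-6-methyl-6-(prop-2-en-1-yl)cyclohex-1-en-1-yl trifluoromethanesulfonate
Product: 8 tert-butyldimethyl{[(1S,2R)-2-methyl-2-(prop-2-en-1-yl)cyclohex-3-en-1-yl]oxy}silane
Conditions: Pd(OAc)2 (cat.), PPh3, HCO2H, n-Bu3N, DMF, 60 °C
Reagents that add atoms: none
Why: Palladium-catalysed formate reduction of the vinyl triflate removes the original carbonyl oxygen and leaves the ring alkene needed for the 1,2-carbonyl transposition.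

Step 6
Reactants: 8 tert-butyldimethyl{[(1S,2R)-2-methyl-2-(prop-2-en-1-yl)cyclohex-3-en-1-yl]oxy}silane
Product: 10 (1RS,3R,4S)-4-(TBSO)-3-(3-hydroxypropyl)-3-methylcyclohexan-1-ol, via bis(9-BBN) adduct 9 (not isolated)
Conditions: 9-BBN (3.5 equiv), THF, 65 °C; then NaOH, H2O2, 0 °C → rt
Reagents that add atoms: hydrogen peroxide, OO
Why: Double hydroboration–oxidation with the bulky borane puts boron on the terminal carbon of the allyl group and on the ring carbon remote from the quaternary centre; the new carbinol is oxidised next, so its configuration is irrelevant.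

Step 7
Reactants: 10 (1RS,3R,4S)-4-(TBSO)-3-(3-hydroxypropyl)-3-methylcyclohexan-1-ol
Product: 11 3-[(1R,2S)-2-(TBSO)-1-methyl-5-oxocyclohexyl]propanal
Conditions: Dess–Martin periodinane, NaHCO3, CH2Cl2, 0 °C → rt
Reagents that add atoms: none
Why: Buffered Dess–Martin oxidation converts both alcohols at once and completes the carbonyl transposition without base that could trigger aldol closure.

Step 8
Reactants: 11 3-[(1R,2S)-2-(TBSO)-1-methyl-5-oxocyclohexyl]propanal; 12 methyl (triphenylphosphoranylidene)acetate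
Product: 13 methyl (2E)-5-[(1R,2S)-2-(TBSO)-1-methyl-5-oxocyclohexyl]pent-2-enoate
Conditions: CH2Cl2, rt
Reagents that add atoms: none
Why: The stabilised Wittig ylide reacts with the aldehyde only and leaves the ketone untouched.

Step 9
Reactants: 13 methyl (2E)-5-[(1R,2S)-2-(TBSO)-1-methyl-5-oxocyclohexyl]pent-2-enoate
Product: 14 methyl 5-[(1R,2S)-2-(TBSO)-1-methyl-5-oxocyclohexyl]pentanoate
Conditions: H2 (1 atm), Pd/C, EtOAc, rt
Reagents that add atoms: none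
Why: Catalytic hydrogenation saturates the conjugated alkene selectively.

Step 10
Reactants: 14 methyl 5-[(1R,2S)-2-(TBSO)-1-methyl-5-oxocyclohexyl]pentanoate
Product: 15 methyl 5-[(7R,8S)-8-(TBSO)-7-methyl-1,4-dioxaspiro[4.5]decan-7-yl]pentanoate
Conditions: Me3SiOCH2CH2OSiMe3, Me3SiOTf (cat.), CH2Cl2, −78 → −20 °C
Reagents that add atoms: 1,2-bis(trimethylsilyloxy)ethane, C[Si](C)(C)OCCO[Si](C)(C)C
Why: Noyori ketalisation masks the ketone under aprotic conditions so that only the ester can be enolised in the next step.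

Step 11
Reactants: 15 methyl 5-[(7R,8S)-8-(TBSO)-7-methyl-1,4-dioxaspiro[4.5]decan-7-yl]pentanoate
Product: 17 methyl (2RS)-2-bromo-5-[(7R,8S)-8-(TBSO)-7-methyl-1,4-dioxaspiro[4.5]decan-7-yl]pentanoate, via silyl ketene acetal 16 (not isolated)
Conditions: LiN(iPr)2, Me3SiCl, THF, −78 °C; then N-bromosuccinimide, −78 → 0 °C
Reagents that add atoms: N-bromosuccinimide, O=C1CCC(=O)N1Br
Why: Bromination of the in situ silyl ketene acetal gives clean α-monobromination of the ester; the new centre is destroyed later.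

Step 12
Reactants: 17 methyl (2RS)-2-bromo-5-[(7R,8S)-8-(TBSO)-7-methyl-1,4-dioxaspiro[4.5]decan-7-yl]pentanoate
Product: 18 methyl (2RS)-2-bromo-5-[(1R,2S)-2-(TBSO)-1-methyl-5-oxocyclohexyl]pentanoate
Conditions: p-TsOH·H2O (10 mol%), THF/H2O (5:1), 40 °C
Reagents that add atoms: water, O
Why: Mild acid hydrolysis of the dioxolane releases the ketone while the hindered secondary silyl ether and the bromo ester survive.

Step 13
Reactants: 18 methyl (2RS)-2-bromo-5-[(1R,2S)-2-(TBSO)-1-methyl-5-oxocyclohexyl]pentanoate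
Product: 21 methyl (1S,2RS,6R,7S)-7-(TBSO)-1-hydroxy-6-methylbicyclo[4.3.1]decane-2-carboxylate, via samarium enolate 19 (not isolated), via samarium aldolate 20 (not isolated)
Conditions: SmI2 (2.5 equiv), THF (0.01 M), −78 → 0 °C; aq. work-up
Reagents that add atoms: none
Why: Samarium diiodide-mediated intramolecular Reformatsky reaction forms the enolate only at the C–Br carbon; it can reach the ketone only from the face of its own tether, so the C1 carbinol is fixed cis-bridged relative to C6.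

Step 14
Reactants: 21 methyl (1S,2RS,6R,7S)-7-(TBSO)-1-hydroxy-6-methylbicyclo[4.3.1]decane-2-carboxylate
Product: 22 methyl (1S,2RS,6R,7S)-7-(TBSO)-6-methyl-1-(TESO)bicyclo[4.3.1]decane-2-carboxylate
Conditions: Et3SiOTf, 2,6-lutidine, CH2Cl2, 0 °C → rt
Reagents that add atoms: triethylsilyl trifluoromethanesulfonate, CC[Si](CC)(CC)OS(=O)(=O)C(F)(F)F
Why: Silylation of the bridgehead tertiary alcohol blocks retro-aldol cleavage in the basic steps that follow.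

Step 15
Reactants: 22 methyl (1S,2RS,6R,7S)-7-(TBSO)-6-methyl-1-(TESO)bicyclo[4.3.1]decane-2-carboxylate
Product: 24 methyl (1S,2RS,6R,7S)-7-(TBSO)-6-methyl-2-(phenylselanyl)-1-(TESO)bicyclo[4.3.1]decane-2-carboxylate, via lithium enolate 23 (not isolated)
Conditions: LiN(iPr)2, THF, −78 → −40 °C; then PhSeBr, −78 °C
Reagents that add atoms: benzeneselenenyl bromide, Br[Se]c1ccccc1
Why: α-Selenenylation of the ester enolate sets up the dehydrogenation; both C2 epimers converge.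

Step 16
Reactants: 24 methyl (1S,2RS,6R,7S)-7-(TBSO)-6-methyl-2-(phenylselanyl)-1-(TESO)bicyclo[4.3.1]decane-2-carboxylate
Product: 26 methyl (1S,6R,7S)-7-(TBSO)-6-methyl-1-(TESO)bicyclo[4.3.1]dec-2-ene-2-carboxylate, via selenoxide 25 (not isolated)
Conditions: 30% H2O2, pyridine, CH2Cl2, 0 °C → rt
Reagents that add atoms: none
Why: Selenoxide syn-elimination can only go toward C3 because C1 carries no hydrogen, giving the C2=C3 enoate.

Step 17
Reactants: 26 methyl (1S,6R,7S)-7-(TBSO)-6-methyl-1-(TESO)bicyclo[4.3.1]dec-2-ene-2-carboxylate; 27 vinylmagnesium bromide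
Product: 29 methyl (1S,2RS,3S,6R,7S)-7-(TBSO)-3-ethenyl-6-methyl-1-(TESO)bicyclo[4.3.1]decane-2-carboxylate, via silyl ketene acetal 28 (not isolated)
Conditions: CH2=CHMgBr, CuBr·SMe2, Me3SiCl, THF, −78 → −30 °C; aq. NH4Cl
Reagents that add atoms: none
Why: Silyl chloride-accelerated cuprate 1,4-addition delivers vinyl to C3 from the exo face, anti to the three-carbon bridge whose axial C8–H shields the inner face, which is the equatorial position required in the target.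

Step 18
Reactants: 29 methyl (1S,2RS,3S,6R,7S)-7-(TBSO)-3-ethenyl-6-methyl-1-(TESO)bicyclo[4.3.1]decane-2-carboxylate
Product: 30 methyl (1S,2S,3S,6R,7S)-7-(TBSO)-3-ethenyl-6-methyl-1-(TESO)bicyclo[4.3.1]decane-2-carboxylate
Conditions: NaOMe, MeOH, rt → 40 °C
Reagents that add atoms: none
Why: Base epimerisation at C2 converges on the trans-diequatorial ester, away from both the vinyl group and the silyloxy group; the silyl ether excludes retro-aldol.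

Step 19
Reactants: 30 methyl (1S,2S,3S,6R,7S)-7-(TBSO)-3-ethenyl-6-methyl-1-(TESO)bicyclo[4.3.1]decane-2-carboxylate
Product: 32 methyl (1S,2S,3S,6R,7S)-7-(TBSO)-3-(2-hydroxyethyl)-6-methyl-1-(TESO)bicyclo[4.3.1]decane-2-carboxylate, via B-alkyl-9-BBN adduct 31 (not isolated)
Conditions: 9-BBN, THF, 0 °C → rt; then 30% H2O2, aq. NaOAc, 0 °C
Reagents that add atoms: hydrogen peroxide, OO
Why: Anti-Markovnikov hydroboration–oxidation of the vinyl group tolerates the ester; the near-neutral oxidation suppresses δ-lactonisation.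

Step 20
Reactants: 32 methyl (1S,2S,3S,6R,7S)-7-(TBSO)-3-(2-hydroxyethyl)-6-methyl-1-(TESO)bicyclo[4.3.1]decane-2-carboxylate
Product: 33 methyl (1S,2S,3S,6R,7S)-7-(TBSO)-6-methyl-3-(2-oxoethyl)-1-(TESO)bicyclo[4.3.1]decane-2-carboxylate
Conditions: Dess–Martin periodinane, NaHCO3, CH2Cl2, 0 °C
Reagents that add atoms: none
Why: Dess–Martin oxidation gives the aldehyde without epimerising C2.

Step 21
Reactants: 33 methyl (1S,2S,3S,6R,7S)-7-(TBSO)-6-methyl-3-(2-oxoethyl)-1-(TESO)bicyclo[4.3.1]decane-2-carboxylate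
Product: 34 methyl (1S,2S,3S,6R,7S)-7-(TBSO)-6-methyl-1-(TESO)-3-[2-(trimethylsilyloxy)ethenyl]bicyclo[4.3.1]decane-2-carboxylate (E/Z mixture)
Conditions: Me3SiOTf (1.1 equiv), Et3N, CH2Cl2, 0 °C; non-aqueous work-up
Reagents that add atoms: trimethylsilyl trifluoromethanesulfonate, C[Si](C)(C)OS(=O)(=O)C(F)(F)F
Why: Soft enolisation silylates the aldehyde only (one α-carbon, C1'), avoiding any strong base near the hindered ester.

Step 22
Reactants: 35 2-methylbut-3-en-2-ol; 36 (E)-but-2-enal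
Product: 37 (2E)-4-hydroxy-4-methylpent-2-enal
Conditions: second-generation Hoveyda–Grubbs catalyst (3 mol%), CH2Cl2, 40 °C, excess 36
Reagents that add atoms: none
Why: Cross-metathesis of the tertiary allylic alcohol with the enal gives the E-configured C3'–C7' unit under thermodynamic control.

Step 23
Reactants: 37 (2E)-4-hydroxy-4-methylpent-2-enal
Product: 38 (2E)-4-methyl-4-(TESO)pent-2-enal
Conditions: Et3SiOTf, 2,6-lutidine, CH2Cl2, −78 °C
Reagents that add atoms: triethylsilyl trifluoromethanesulfonate, CC[Si](CC)(CC)OS(=O)(=O)C(F)(F)F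
Why: Silylation protects the tertiary alcohol against the Lewis acid of the next step; the enal has no γ-hydrogen and cannot enolise.

Step 24
Reactants: 34 methyl (1S,2S,3S,6R,7S)-7-(TBSO)-6-methyl-1-(TESO)-3-[2-(trimethylsilyloxy)ethenyl]bicyclo[4.3.1]decane-2-carboxylate; 38 (2E)-4-methyl-4-(TESO)pent-2-enal
Product: 39 methyl (1S,2S,3S,6R,7S)-7-(TBSO)-3-[(4E)-3-hydroxy-6-methyl-1-oxo-6-(TESO)hept-4-en-2-yl]-6-methyl-1-(TESO)bicyclo[4.3.1]decane-2-carboxylate (mixture at C2' and C3')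
Conditions: BF3·OEt2, CH2Cl2, −78 °C; aq. NaHCO3
Reagents that add atoms: none
Why: Mukaiyama aldol 1,2-addition of the aldehyde enol silane to the non-enolisable enal forms the C2'–C3' bond; both new centres are removed in the next step.

Step 25
Reactants: 39 methyl (1S,2S,3S,6R,7S)-7-(TBSO)-3-[(4E)-3-hydroxy-6-methyl-1-oxo-6-(TESO)hept-4-en-2-yl]-6-methyl-1-(TESO)bicyclo[4.3.1]decane-2-carboxylate
Product: 41 methyl (1S,2S,3R,6R,7S)-7-(TBSO)-6-methyl-3-[(2E,4E)-6-methyl-1-oxo-6-(TESO)hepta-2,4-dien-2-yl]-1-(TESO)bicyclo[4.3.1]decane-2-carboxylate, via mesylate 40 (not isolated)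
Conditions: MsCl, Et3N, CH2Cl2, 0 °C; then DBU, rt
Reagents that add atoms: none
Why: E1cB dehydration through the aldehyde enolate gives the conjugated dienal with the 2E geometry (formyl trans to the dienyl carbon) typical of aldol condensation.

Step 26
Reactants: 41 methyl (1S,2S,3R,6R,7S)-7-(TBSO)-6-methyl-3-[(2E,4E)-6-methyl-1-oxo-6-(TESO)hepta-2,4-dien-2-yl]-1-(TESO)bicyclo[4.3.1]decane-2-carboxylate
Product: 42 methyl (1S,2S,3R,6R,7S)-7-(TBSO)-3-[(2E,4E)-1-hydroxy-6-methyl-6-(TESO)hepta-2,4-dien-2-yl]-6-methyl-1-(TESO)bicyclo[4.3.1]decane-2-carboxylate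
Conditions: NaBH4, CeCl3·7H2O, MeOH, −20 → 0 °C
Reagents that add atoms: none
Why: Luche reduction gives clean 1,2-reduction of the dienal and leaves the methyl ester alone.

Step 27
Reactants: 42 methyl (1S,2S,3R,6R,7S)-7-(TBSO)-3-[(2E,4E)-1-hydroxy-6-methyl-6-(TESO)hepta-2,4-dien-2-yl]-6-methyl-1-(TESO)bicyclo[4.3.1]decane-2-carboxylate
Product: 43 methyl (1S,2S,3R,6R,7S)-3-[(2E,4E)-1-acetoxy-6-methyl-6-(TESO)hepta-2,4-dien-2-yl]-7-(TBSO)-6-methyl-1-(TESO)bicyclo[4.3.1]decane-2-carboxylate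
Conditions: Ac2O, pyridine, DMAP (cat.), CH2Cl2, 0 °C, directly on crude 42
Reagents that add atoms: acetic anhydride, CC(=O)OC(C)=O
Why: The primary allylic alcohol is the only free hydroxyl, and immediate acetylation prevents δ-lactonisation onto the C2 ester.

Step 28
Reactants: 43 methyl (1S,2S,3R,6R,7S)-3-[(2E,4E)-1-acetoxy-6-methyl-6-(TESO)hepta-2,4-dien-2-yl]-7-(TBSO)-6-methyl-1-(TESO)bicyclo[4.3.1]decane-2-carboxylate
Product: 44 methyl (1S,2S,3R,6R,7S)-3-[(2E,4E)-1-acetoxy-6-hydroxy-6-methylhepta-2,4-dien-2-yl]-1,7-dihydroxy-6-methylbicyclo[4.3.1]decane-2-carboxylate (CNP0302883.3)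
Conditions: Bu4NF, AcOH (1:1, excess), THF, rt → 45 °C
Reagents that add atoms: none
Why: Acetic acid-buffered fluoride removes all three silyl ethers under near-neutral conditions, sparing the acetate, the methyl ester and the ionisation-prone tertiary dienyl alcohol.

## Compound list

1 | 2-methylcyclohexane-1,3-dione | CC1C(=O)CCCC1=O | starting material
2 | allyl bromide | C=CCBr | starting material
3 | 2-methyl-2-(prop-2-en-1-yl)cyclohexane-1,3-dione | C=CCC1(C)C(=O)CCCC1=O | intermediate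
4 | (2S,3S)-3-hydroxy-2-methyl-2-(prop-2-en-1-yl)cyclohexan-1-one | C=CC[C@]1(C)C(=O)CCC[C@@H]1O | intermediate
5 | (2S,3S)-3-(TBSO)-2-methyl-2-(prop-2-en-1-yl)cyclohexan-1-one | C=CC[C@]1(C)C(=O)CCC[C@@H]1O[Si](C)(C)C(C)(C)C | intermediate
6 | potassium enolate of 5 | C=CC[C@]1(C)C([O-])=CCC[C@@H]1O[Si](C)(C)C(C)(C)C.[K+] | intermediate (not isolated)
7 | (5S,6S)-5-(TBSO)-6-methyl-6-(prop-2-en-1-yl)cyclohex-1-en-1-yl trifluoromethanesulfonate | C=CC[C@]1(C)C(OS(=O)(=O)C(F)(F)F)=CCC[C@@H]1O[Si](C)(C)C(C)(C)C | intermediate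
8 | tert-butyldimethyl{[(1S,2R)-2-methyl-2-(prop-2-en-1-yl)cyclohex-3-en-1-yl]oxy}silane | C=CC[C@]1(C)C=CCC[C@@H]1O[Si](C)(C)C(C)(C)C | intermediate
9 | bis(9-BBN) adduct of 8 (boron on the chain terminus and on the ring carbon remote from the quaternary centre) | B1(C2CCCC1CCC2)CCC[C@]3(C)CC(B4C5CCCC4CCC5)CC[C@@H]3O[Si](C)(C)C(C)(C)C | intermediate (not isolated)
10 | (1RS,3R,4S)-4-(TBSO)-3-(3-hydroxypropyl)-3-methylcyclohexan-1-ol | OCCC[C@]1(C)CC(O)CC[C@@H]1O[Si](C)(C)C(C)(C)C | intermediate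
11 | 3-[(1R,2S)-2-(TBSO)-1-methyl-5-oxocyclohexyl]propanal | O=CCC[C@]1(C)CC(=O)CC[C@@H]1O[Si](C)(C)C(C)(C)C | intermediate
12 | methyl (triphenylphosphoranylidene)acetate | COC(=O)C=P(c1ccccc1)(c1ccccc1)c1ccccc1 | starting material
13 | methyl (2E)-5-[(1R,2S)-2-(TBSO)-1-methyl-5-oxocyclohexyl]pent-2-enoate | COC(=O)/C=C/CC[C@]1(C)CC(=O)CC[C@@H]1O[Si](C)(C)C(C)(C)C | intermediate
14 | methyl 5-[(1R,2S)-2-(TBSO)-1-methyl-5-oxocyclohexyl]pentanoate | COC(=O)CCCC[C@]1(C)CC(=O)CC[C@@H]1O[Si](C)(C)C(C)(C)C | intermediate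
15 | methyl 5-[(7R,8S)-8-(TBSO)-7-methyl-1,4-dioxaspiro[4.5]decan-7-yl]pentanoate | COC(=O)CCCC[C@]1(C)CC2(CC[C@@H]1O[Si](C)(C)C(C)(C)C)OCCO2 | intermediate
16 | methyl trimethylsilyl ketene acetal of 15 | COC(O[Si](C)(C)C)=CCCC[C@]1(C)CC2(CC[C@@H]1O[Si](C)(C)C(C)(C)C)OCCO2 | intermediate (not isolated)
17 | methyl (2RS)-2-bromo-5-[(7R,8S)-8-(TBSO)-7-methyl-1,4-dioxaspiro[4.5]decan-7-yl]pentanoate | COC(=O)C(Br)CCC[C@]1(C)CC2(CC[C@@H]1O[Si](C)(C)C(C)(C)C)OCCO2 | intermediate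
18 | methyl (2RS)-2-bromo-5-[(1R,2S)-2-(TBSO)-1-methyl-5-oxocyclohexyl]pentanoate | COC(=O)C(Br)CCC[C@]1(C)CC(=O)CC[C@@H]1O[Si](C)(C)C(C)(C)C | intermediate
19 | samarium enolate (trivalent samarium, diiodide) of the ester of 18 | COC(O[Sm](I)I)=CCCC[C@]1(C)CC(=O)CC[C@@H]1O[Si](C)(C)C(C)(C)C | intermediate (not isolated)
20 | samarium aldolate of 21 | COC(=O)C1CCC[C@]2(C)C[C@@]1(O[Sm](I)I)CC[C@@H]2O[Si](C)(C)C(C)(C)C | intermediate (not isolated)
21 | methyl (1S,2RS,6R,7S)-7-(TBSO)-1-hydroxy-6-methylbicyclo[4.3.1]decane-2-carboxylate | COC(=O)C1CCC[C@]2(C)C[C@@]1(O)CC[C@@H]2O[Si](C)(C)C(C)(C)C | intermediate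
22 | methyl (1S,2RS,6R,7S)-7-(TBSO)-6-methyl-1-(TESO)bicyclo[4.3.1]decane-2-carboxylate | COC(=O)C1CCC[C@]2(C)C[C@@]1(O[Si](CC)(CC)CC)CC[C@@H]2O[Si](C)(C)C(C)(C)C | intermediate
23 | lithium enolate of 22 | COC([O-])=C1CCC[C@]2(C)C[C@@]1(O[Si](CC)(CC)CC)CC[C@@H]2O[Si](C)(C)C(C)(C)C.[Li+] | intermediate (not isolated)
24 | methyl (1S,2RS,6R,7S)-7-(TBSO)-6-methyl-2-(phenylselanyl)-1-(TESO)bicyclo[4.3.1]decane-2-carboxylate | COC(=O)C1([Se]c3ccccc3)CCC[C@]2(C)C[C@@]1(O[Si](CC)(CC)CC)CC[C@@H]2O[Si](C)(C)C(C)(C)C | intermediate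
25 | selenoxide of 24 | COC(=O)C1([Se](=O)c3ccccc3)CCC[C@]2(C)C[C@@]1(O[Si](CC)(CC)CC)CC[C@@H]2O[Si](C)(C)C(C)(C)C | intermediate (not isolated)
26 | methyl (1S,6R,7S)-7-(TBSO)-6-methyl-1-(TESO)bicyclo[4.3.1]dec-2-ene-2-carboxylate | COC(=O)C1=CCC[C@]2(C)C[C@@]1(O[Si](CC)(CC)CC)CC[C@@H]2O[Si](C)(C)C(C)(C)C | intermediate
27 | vinylmagnesium bromide | C=C[Mg]Br | starting material
28 | methyl trimethylsilyl ketene acetal of 29 | COC(O[Si](C)(C)C)=C1[C@H](C=C)CC[C@]2(C)C[C@@]1(O[Si](CC)(CC)CC)CC[C@@H]2O[Si](C)(C)C(C)(C)C | intermediate (not isolated)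
29 | methyl (1S,2RS,3S,6R,7S)-7-(TBSO)-3-ethenyl-6-methyl-1-(TESO)bicyclo[4.3.1]decane-2-carboxylate | COC(=O)C1[C@H](C=C)CC[C@]2(C)C[C@@]1(O[Si](CC)(CC)CC)CC[C@@H]2O[Si](C)(C)C(C)(C)C | intermediate
30 | methyl (1S,2S,3S,6R,7S)-7-(TBSO)-3-ethenyl-6-methyl-1-(TESO)bicyclo[4.3.1]decane-2-carboxylate | COC(=O)[C@H]1[C@H](C=C)CC[C@]2(C)C[C@@]1(O[Si](CC)(CC)CC)CC[C@@H]2O[Si](C)(C)C(C)(C)C | intermediate
31 | B-alkyl-9-BBN adduct of 30 | COC(=O)[C@H]1[C@H](CCB3C4CCCC3CCC4)CC[C@]2(C)C[C@@]1(O[Si](CC)(CC)CC)CC[C@@H]2O[Si](C)(C)C(C)(C)C | intermediate (not isolated)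
32 | methyl (1S,2S,3S,6R,7S)-7-(TBSO)-3-(2-hydroxyethyl)-6-methyl-1-(TESO)bicyclo[4.3.1]decane-2-carboxylate | COC(=O)[C@H]1[C@H](CCO)CC[C@]2(C)C[C@@]1(O[Si](CC)(CC)CC)CC[C@@H]2O[Si](C)(C)C(C)(C)C | intermediate
33 | methyl (1S,2S,3S,6R,7S)-7-(TBSO)-6-methyl-3-(2-oxoethyl)-1-(TESO)bicyclo[4.3.1]decane-2-carboxylate | COC(=O)[C@H]1[C@H](CC=O)CC[C@]2(C)C[C@@]1(O[Si](CC)(CC)CC)CC[C@@H]2O[Si](C)(C)C(C)(C)C | intermediate
34 | methyl (1S,2S,3S,6R,7S)-7-(TBSO)-6-methyl-1-(TESO)-3-[2-(trimethylsilyloxy)ethenyl]bicyclo[4.3.1]decane-2-carboxylate (E/Z) | COC(=O)[C@H]1[C@H](C=CO[Si](C)(C)C)CC[C@]2(C)C[C@@]1(O[Si](CC)(CC)CC)CC[C@@H]2O[Si](C)(C)C(C)(C)C | intermediate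
35 | 2-methylbut-3-en-2-ol | C=CC(C)(C)O | starting material
36 | (E)-but-2-enal | C/C=C/C=O | starting material
37 | (2E)-4-hydroxy-4-methylpent-2-enal | CC(C)(O)/C=C/C=O | intermediate
38 | (2E)-4-methyl-4-(TESO)pent-2-enal | CC[Si](CC)(CC)OC(C)(C)/C=C/C=O | intermediate
39 | methyl (1S,2S,3S,6R,7S)-7-(TBSO)-3-[(4E)-3-hydroxy-6-methyl-1-oxo-6-(TESO)hept-4-en-2-yl]-6-methyl-1-(TESO)bicyclo[4.3.1]decane-2-carboxylate | COC(=O)[C@H]1[C@H](C(C=O)C(O)/C=C/C(C)(C)O[Si](CC)(CC)CC)CC[C@]2(C)C[C@@]1(O[Si](CC)(CC)CC)CC[C@@H]2O[Si](C)(C)C(C)(C)C | intermediate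
40 | methanesulfonate of 39 | COC(=O)[C@H]1[C@H](C(C=O)C(OS(C)(=O)=O)/C=C/C(C)(C)O[Si](CC)(CC)CC)CC[C@]2(C)C[C@@]1(O[Si](CC)(CC)CC)CC[C@@H]2O[Si](C)(C)C(C)(C)C | intermediate (not isolated)
41 | methyl (1S,2S,3R,6R,7S)-7-(TBSO)-6-methyl-3-[(2E,4E)-6-methyl-1-oxo-6-(TESO)hepta-2,4-dien-2-yl]-1-(TESO)bicyclo[4.3.1]decane-2-carboxylate | COC(=O)[C@H]1[C@H](/C(=C\C=C\C(C)(C)O[Si](CC)(CC)CC)C=O)CC[C@]2(C)C[C@@]1(O[Si](CC)(CC)CC)CC[C@@H]2O[Si](C)(C)C(C)(C)C | intermediate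
42 | methyl (1S,2S,3R,6R,7S)-7-(TBSO)-3-[(2E,4E)-1-hydroxy-6-methyl-6-(TESO)hepta-2,4-dien-2-yl]-6-methyl-1-(TESO)bicyclo[4.3.1]decane-2-carboxylate | COC(=O)[C@H]1[C@H](/C(=C\C=C\C(C)(C)O[Si](CC)(CC)CC)CO)CC[C@]2(C)C[C@@]1(O[Si](CC)(CC)CC)CC[C@@H]2O[Si](C)(C)C(C)(C)C | intermediate
43 | methyl (1S,2S,3R,6R,7S)-3-[(2E,4E)-1-acetoxy-6-methyl-6-(TESO)hepta-2,4-dien-2-yl]-7-(TBSO)-6-methyl-1-(TESO)bicyclo[4.3.1]decane-2-carboxylate | COC(=O)[C@H]1[C@H](/C(=C\C=C\C(C)(C)O[Si](CC)(CC)CC)COC(C)=O)CC[C@]2(C)C[C@@]1(O[Si](CC)(CC)CC)CC[C@@H]2O[Si](C)(C)C(C)(C)C | intermediate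
44 | methyl (1S,2S,3R,6R,7S)-3-[(2E,4E)-1-acetoxy-6-hydroxy-6-methylhepta-2,4-dien-2-yl]-1,7-dihydroxy-6-methylbicyclo[4.3.1]decane-2-carboxylate | COC(=O)[C@H]1[C@H](/C(=C\C=C\C(C)(C)O)COC(C)=O)CC[C@]2(C)C[C@@]1(O)CC[C@@H]2O | target

## Step count and risks

Total steps: 28. Longest linear sequence: 26 (steps 1–21 and 24–28); the side-chain enal 38 takes 2 steps (22–23).

Three steps most likely to fail:

Step 13 (seven-membered Reformatsky closure onto a ketone; the enolate may simply be protonated). Fallback: close the ring at C2=C3 by metathesis instead of at C1–C2 by aldol. It sets out from 11. Salt-free Ph3P=CH2 (THF, −78 °C) methylenates only the aldehyde to give (3R,4S)-3-(but-3-en-1-yl)-4-(TBSO)-3-methylcyclohexan-1-one F1. The lithium enolate of methyl 2-(phenylselanyl)propanoate (LiN(iPr)2, THF, −78 °C) adds to the ketone to give methyl 2-[(1S,3R,4S)-3-(but-3-en-1-yl)-4-(TBSO)-1-hydroxy-3-methylcyclohexyl]-2-(phenylselanyl)propanoate F2, together with its C1 epimer. H2O2/pyridine gives methyl 2-[(1S,3R,4S)-3-(but-3-en-1-yl)-4-(TBSO)-1-hydroxy-3-methylcyclohexyl]prop-2-enoate F3 by selenoxide elimination toward the methyl group. Et3SiOTf/2,6-lutidine gives its triethylsilyl ether F4. Ring-closing metathesis (second-generation Hoveyda–Grubbs catalyst, toluene, 80 °C) then comes back to the route at 26. Only the C1 epimer with the acrylate cis to the butenyl chain can close, so the other epimer is removed at this point.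

Step 17 (cuprate addition to a trisubstituted enoate flanked by a quaternary silyloxy carbon). Fallback: make the acceptor an enal, which is far more reactive. It sets out from 26. i-Bu2AlH (CH2Cl2, −78 °C) gives [(1S,6R,7S)-7-(TBSO)-6-methyl-1-(TESO)bicyclo[4.3.1]dec-2-en-2-yl]methanol F5. MnO2 gives (1S,6R,7S)-7-(TBSO)-6-methyl-1-(TESO)bicyclo[4.3.1]dec-2-ene-2-carbaldehyde F6. CH2=CHMgBr/CuBr·SMe2/Me3SiCl, then Et3N equilibration, gives (1S,2S,3S,6R,7S)-7-(TBSO)-3-ethenyl-6-methyl-1-(TESO)bicyclo[4.3.1]decane-2-carbaldehyde F7. NaClO2/NaH2PO4/2-methylbut-2-ene gives the corresponding (1S,2S,3S,6R,7S)-2-carboxylic acid F8. Me3SiCHN2 in MeOH/toluene then comes back to the route at 30.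

Step 24 (Mukaiyama aldol of an aldehyde enol silane with an enal; 1,4-addition or oligomerisation may compete). Fallback: build the dienal by cross-coupling at C3'–C4' instead of aldol at C2'–C3'. It sets out from 33. Eschenmoser's salt (Me2N=CH2 iodide) and Et3N give the Mannich base methyl (1S,2S,3S,6R,7S)-7-(TBSO)-3-[3-(dimethylamino)-1-oxopropan-2-yl]-6-methyl-1-(TESO)bicyclo[4.3.1]decane-2-carboxylate F9. It loses dimethylamine to give methyl (1S,2S,3R,6R,7S)-7-(TBSO)-6-methyl-3-(3-oxoprop-1-en-2-yl)-1-(TESO)bicyclo[4.3.1]decane-2-carboxylate F10. Br2 (CH2Cl2, −78 °C) gives the 2,3-dibromo aldehyde methyl (1S,2S,3R,6R,7S)-7-(TBSO)-3-(1,2-dibromo-3-oxopropan-2-yl)-6-methyl-1-(TESO)bicyclo[4.3.1]decane-2-carboxylate F11. Et3N converts it into methyl (1S,2S,3R,6R,7S)-3-[(1E)-1-bromo-3-oxoprop-1-en-2-yl]-7-(TBSO)-6-methyl-1-(TESO)bicyclo[4.3.1]decane-2-carboxylate F12. Suzuki–Miyaura coupling (Pd(PPh3)4, K3PO4, THF/H2O, 50 °C) with triethyl{[(3E)-2-methyl-4-(4,4,5,5-tetramethyl-1,3,2-dioxaborolan-2-yl)but-3-en-2-yl]oxy}silane F13, the triethylsilyl ether of the commercial alkenyl pinacol boronate, then comes back to the route at 41 with retention of both alkene geometries.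

## Further compounds

F1 | step 13 | (3R,4S)-3-(but-3-en-1-yl)-4-(TBSO)-3-methylcyclohexan-1-one | C=CCC[C@]1(C)CC(=O)CC[C@@H]1O[Si](C)(C)C(C)(C)C
F2 | step 13 | methyl 2-[(1S,3R,4S)-3-(but-3-en-1-yl)-4-(TBSO)-1-hydroxy-3-methylcyclohexyl]-2-(phenylselanyl)propanoate | C=CCC[C@]1(C)C[C@](O)(C(C)([Se]c2ccccc2)C(=O)OC)CC[C@@H]1O[Si](C)(C)C(C)(C)C
F3 | step 13 | methyl 2-[(1S,3R,4S)-3-(but-3-en-1-yl)-4-(TBSO)-1-hydroxy-3-methylcyclohexyl]prop-2-enoate | C=CCC[C@]1(C)C[C@](O)(C(=C)C(=O)OC)CC[C@@H]1O[Si](C)(C)C(C)(C)C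
F4 | step 13 | methyl 2-[(1S,3R,4S)-3-(but-3-en-1-yl)-4-(TBSO)-3-methyl-1-(TESO)cyclohexyl]prop-2-enoate | C=CCC[C@]1(C)C[C@](O[Si](CC)(CC)CC)(C(=C)C(=O)OC)CC[C@@H]1O[Si](C)(C)C(C)(C)C
F5 | step 17 | [(1S,6R,7S)-7-(TBSO)-6-methyl-1-(TESO)bicyclo[4.3.1]dec-2-en-2-yl]methanol | OCC1=CCC[C@]2(C)C[C@@]1(O[Si](CC)(CC)CC)CC[C@@H]2O[Si](C)(C)C(C)(C)C
F6 | step 17 | (1S,6R,7S)-7-(TBSO)-6-methyl-1-(TESO)bicyclo[4.3.1]dec-2-ene-2-carbaldehyde | O=CC1=CCC[C@]2(C)C[C@@]1(O[Si](CC)(CC)CC)CC[C@@H]2O[Si](C)(C)C(C)(C)C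
F7 | step 17 | (1S,2S,3S,6R,7S)-7-(TBSO)-3-ethenyl-6-methyl-1-(TESO)bicyclo[4.3.1]decane-2-carbaldehyde | O=C[C@H]1[C@H](C=C)CC[C@]2(C)C[C@@]1(O[Si](CC)(CC)CC)CC[C@@H]2O[Si](C)(C)C(C)(C)C
F8 | step 17 | (1S,2S,3S,6R,7S)-7-(TBSO)-3-ethenyl-6-methyl-1-(TESO)bicyclo[4.3.1]decane-2-carboxylic acid | OC(=O)[C@H]1[C@H](C=C)CC[C@]2(C)C[C@@]1(O[Si](CC)(CC)CC)CC[C@@H]2O[Si](C)(C)C(C)(C)C
F9 | step 24 | methyl (1S,2S,3S,6R,7S)-7-(TBSO)-3-[3-(dimethylamino)-1-oxopropan-2-yl]-6-methyl-1-(TESO)bicyclo[4.3.1]decane-2-carboxylate | COC(=O)[C@H]1[C@H](C(CN(C)C)C=O)CC[C@]2(C)C[C@@]1(O[Si](CC)(CC)CC)CC[C@@H]2O[Si](C)(C)C(C)(C)C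
F10 | step 24 | methyl (1S,2S,3R,6R,7S)-7-(TBSO)-6-methyl-3-(3-oxoprop-1-en-2-yl)-1-(TESO)bicyclo[4.3.1]decane-2-carboxylate | COC(=O)[C@H]1[C@H](C(=C)C=O)CC[C@]2(C)C[C@@]1(O[Si](CC)(CC)CC)CC[C@@H]2O[Si](C)(C)C(C)(C)C
F11 | step 24 | methyl (1S,2S,3R,6R,7S)-7-(TBSO)-3-(1,2-dibromo-3-oxopropan-2-yl)-6-methyl-1-(TESO)bicyclo[4.3.1]decane-2-carboxylate | COC(=O)[C@H]1[C@H](C(Br)(CBr)C=O)CC[C@]2(C)C[C@@]1(O[Si](CC)(CC)CC)CC[C@@H]2O[Si](C)(C)C(C)(C)C
F12 | step 24 | methyl (1S,2S,3R,6R,7S)-3-[(1E)-1-bromo-3-oxoprop-1-en-2-yl]-7-(TBSO)-6-methyl-1-(TESO)bicyclo[4.3.1]decane-2-carboxylate | COC(=O)[C@H]1[C@H](/C(=C\Br)C=O)CC[C@]2(C)C[C@@]1(O[Si](CC)(CC)CC)CC[C@@H]2O[Si](C)(C)C(C)(C)C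
F13 | step 24 | triethyl{[(3E)-2-methyl-4-(4,4,5,5-tetramethyl-1,3,2-dioxaborolan-2-yl)but-3-en-2-yl]oxy}silane | CC[Si](CC)(CC)OC(C)(C)/C=C/B1OC(C)(C)C(C)(C)O1
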